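The numbers in the tables were computed on assumed constants, and the scatter is random.

**The questions.** 5 questions stand here: which flask gives the most target, and how much target each flask holds at the end.

| setting | red | grey | violet | south-east | south | west | north-west |
|---|---|---|---|---|---|---|---|
| starting material | 0.50 M | 1.1 M | 0.74 M | 0.74 M | 0.74 M | 0.74 M | 0.74 M |
| capture agent | 0.74 M | 0.74 M | 0.37 M | 0.740 M | 0.740 M | 0.740 M | 0.740 M |
| temperature | 10 °C | 32 °C | 10 °C |  | 40 °C | 0 °C | 20 °C |
| remark | run made earlier | run made earlier | run made earlier | at 40 °C until 2.5 h, from then on at 0 °C |  |  |  |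
| time |  |  |  | 8.0 h | 8.0 h | 8.0 h | 8.0 h |

| run | time / h | target / % | starting material / % |
|---|---|---|---|
| red | 2.00 | 1.8 | 97.3 |
| red | 6.00 | 0 | 97.7 |
| red | 12.0 | 1.9 | 97.3 |
| red | 20.0 | 4.6 | 93.1 |
| red | 25.0 | 5.4 | 93.8 |
| grey | 0.500 | 0.2 | 98.6 |
| grey | 1.00 | 3.8 | 94.5 |
| grey | 2.00 | 8.0 | 88.2 |
| grey | 3.00 | 10.6 | 82.8 |
| grey | 6.00 | 19.4 | 66.6 |
| violet | 2.00 | 0.1 | 99.5 |
| violet | 6.00 | 0 | 98.0 |
| violet | 12.0 | 4.2 | 96.1 |
| violet | 20.0 | 4.4 | 91.9 |
| violet | 25.0 | 5.2 | 92.5 |

(each reading ± 1 percentage point)

- percent here means starting material units held: one side product counts as two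
- what may be going on: starting material -> target; starting material <-> intermediate A; intermediate A -> intermediate B; intermediate B <-> intermediate C; intermediate A <-> intermediate D; capture agent + intermediate B -> trapped intermediate; starting material + intermediate C -> side product

- the best flask by amount of target, in percent of the starting material charged; "all alike" if 1.5 percentage points covers them all (south-east / south / west / north-west / all alike)
- amount of target at the end, in percent of the starting material charged, south-east
- amount of target at the end, in percent of the starting material charged, south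
- amount of target at the end, in percent of the starting material charged, west
- amount of target at the end, in percent of the starting material charged, north-west

**Target share.** The grey run has lost 33.4% of its charge by 6.00 h and holds 19.4% target. So its target share (selectivity), the target gained per starting material lost, reads 0.581. I treat this share as a constant, and then each flask needs one thing more, its conversion.

**Time ladder.** I read the loss of starting material as first order. That gives 0.0677 h⁻¹ in the grey run and, taking red and violet together, 0.00284 h⁻¹ at 10 °C, a factor of 23.9. A straight line of ln k against temperature then gives lifetimes of starting material, from the shortest up. At 40 °C it is 4.66 h, shorter than the 8.0 h of the south flask, so I reckon south at a conversion of 82.1%. At 20 °C it is 83.3 h and at 0 °C it is 1490 h, both longer than 8.0 h, so I reckon north-west at 9.16% and west at 0.536%.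

**My reckoning.** Share times conversion gives 47.7% for south, 5.32% for north-west and 0.311% for west. I reckon south-east at a conversion of 41.5% by 2.5 h, which is worth 24.1%. Its cold stretch is a correction, 0.13 percentage points, far less than that. So I name south, which stands above the others.

**The forecast.** The forecast also names south, with 20.5%, 43%, 0.4% and 6.5% for south-east, south, west and north-west, its figure for south being lower than mine, and says “the cold stretch adds almost nothing”.

**The result.** South gives the most, with 42.6%; south-east gives 20.3%, west 0.403%, north-west 6.45%.

    starting material → target (k = 0.100 h⁻¹, Ea = 94.0 kJ mol⁻¹)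
    starting material ⇌ intermediate A (K = 2.40, k = 0.0840 h⁻¹, Ea = 106 kJ mol⁻¹, ΔH = 15.0 kJ mol⁻¹)
    intermediate A → intermediate B (k = 0.0250 h⁻¹, Ea = 96.0 kJ mol⁻¹)
    intermediate B ⇌ intermediate C (K = 7.70, k = 0.110 h⁻¹, Ea = 98.0 kJ mol⁻¹, ΔH = −21.0 kJ mol⁻¹)
    intermediate A ⇌ intermediate D (K = 0.790, k = 0.900 h⁻¹, Ea = 95.0 kJ mol⁻¹, ΔH = 1.00 kJ mol⁻¹)
    capture agent + intermediate B → trapped intermediate (k = 5.10 L mol⁻¹ h⁻¹, Ea = 62.0 kJ mol⁻¹)
    starting material + intermediate C → side product (k = 0.460 L mol⁻¹ h⁻¹, Ea = 65.0 kJ mol⁻¹)
    (constants at 40 °C)

South keeps 25% of its starting material at 8.00 h, so it converts 75.0%, less than my 82.1%. Its target share is 0.568, beside the 0.581 carried from the grey run. The carried share on that conversion gives 43.6% for south, against my 47.7%.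

**Second flask.** A flask like south at 25 °C keeps 80.6% starting material, so the carried share gives 11.3% target. The computed amount is 11.7%.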